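## Retrosynthetic overview

1. The last bond made is the side-chain ester C–O: target 35 comes from the bis-silylated acrylic acid 32 (C14 half) and the bicyclic lactone diol 19 (C15 half), by Yamaguchi esterification and one fluoride deprotection.
2. Both halves come from (S)-cryptone 4, whose ring is the first one formed (organocatalytic Michael addition and aldol condensation of 1 and 2).
3. Diol 19: allene [2+2] photocycloaddition on 4 (cyclobutane, sets the cis C9a/C5a pair trans to isopropyl), convex-face hydroxymethylation of the ketone (C9), oxidative opening of the cyclobutane to CO2H and CHO, then ester tether and ring-closing metathesis to the seven-membered lactone (last ring).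
4. Acid 32: trans conjugate alkynylation of 4 with enolate trapping, enol triflate carbonylation to the ring CH2OH, then syn-hydrostannation, iodination and carbonylation of the alkyne to the (E)-2-(silyloxymethyl)acrylic acid.

Assumption: cryptone 4 is obtained in about 90% ee, and the minor diastereomers this causes after fragment union are removed by chromatography at step 23.

## Route

Step 1
Reactants: 1 3-methylbutanal; 2 but-3-en-2-one
Product: 4 (4S)-4-(propan-2-yl)cyclohex-2-en-1-one [(S)-cryptone], via keto aldehyde 3 (not isolated)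
Conditions: (S)-2-{bis[3,5-bis(trifluoromethyl)phenyl][(trimethylsilyl)oxy]methyl}pyrrolidine (5 mol%), ethyl 3,4-dihydroxybenzoate (20 mol%), neat, 4 °C; then LiOH (cat.), iPrOH, rt
Reagents that add atoms: none
Why: Enamine-catalysed (Jørgensen–Hayashi) Michael addition to the enone occurs on the enamine face opposite the bulky diaryl(silyloxy)methyl group and sets C4 as S, and the 1,5-keto aldehyde then closes by intramolecular aldol condensation (Robinson-type annulation).

Step 2
Reactants: 4 (S)-cryptone; 5 propa-1,2-diene (allene)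
Product: 6 (1R,5S,6S)-8-methylidene-5-(propan-2-yl)bicyclo[4.2.0]octan-2-one
Conditions: hν (medium-pressure mercury lamp, Pyrex filter), excess allene, THF, −78 °C
Reagents that add atoms: none
Why: Enone–allene [2+2] photocycloaddition gives the head-to-head, cis-fused methylenecyclobutane, with the first bond forming at the enone β-carbon anti to the neighbouring isopropyl group, so both new C–C bonds are cis to each other and trans to isopropyl (minor syn isomer removed by chromatography).

Step 3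
Reactants: 6 photoadduct ketone
Product: 8 (1R,2R,5S,6S)-2-(hydroxymethyl)-8-methylidene-5-(propan-2-yl)bicyclo[4.2.0]octan-2-ol, via silylcarbinol 7 (not isolated)
Conditions: (iPrO)Me2SiCH2MgCl, THF, 0 °C; then 30% H2O2, KF, KHCO3, MeOH/THF, rt
Reagents that add atoms: (isopropoxydimethylsilyl)methylmagnesium chloride, CC(C)O[Si](C)(C)C[Mg]Cl; hydrogen peroxide, OO
Why: Tamao nucleophilic hydroxymethylation, in which the weakly basic silylmethyl Grignard reagent adds to the cis-fused bicyclic ketone from the convex face (anti to the axial cyclobutane bond at C1), so CH2 ends trans and the tertiary OH cis to C8, and Tamao oxidation then turns C–Si into C–OH without touching the stereocentre.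

Step 4
Reactants: 8 diol
Product: 9 acetonide of 8 [(1R,2R,5S,6S)-2',2'-dimethyl-8-methylidene-5-(propan-2-yl)spiro[bicyclo[4.2.0]octane-2,4'-[1,3]dioxolane]]
Conditions: Me2C(OMe)2, pyridinium p-toluenesulfonate (cat.), acetone, rt
Reagents that add atoms: 2,2-dimethoxypropane, COC(C)(C)OC
Why: Acid-catalysed transketalisation ties the primary/tertiary 1,2-diol into a dioxolane, which masks both hydroxyls and blocks retro-aldol cleavage once C8 becomes a ketone.

Step 5
Reactants: 9 acetonide
Product: 10 cyclobutanone [(1S,2R,5S,6S)-2',2'-dimethyl-5-(propan-2-yl)spiro[bicyclo[4.2.0]octane-2,4'-[1,3]dioxolan]-8-one; numbering as in 6]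
Conditions: O3, CH2Cl2/MeOH, −78 °C; then Me2S, −78 °C to rt
Reagents that add atoms: ozone, O=[O+][O-]
Why: Ozonolysis of the exocyclic 1,1-disubstituted alkene with reductive work-up gives the cyclobutanone, while the acetonide and the saturated skeleton are inert at −78 °C.

Step 6
Reactants: 10 cyclobutanone
Product: 11 trimethylsilyl enol ether of 10 with the C7=C8 double bond [(1S,2R,5S,6R); numbering as in 6]
Conditions: LiN(iPr)2, THF, −78 °C; then Me3SiCl, −78 °C
Reagents that add atoms: chlorotrimethylsilane, C[Si](C)(C)Cl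
Why: Kinetic enolisation by the hindered amide base removes a proton from the open C7 methylene and not from the ring-fusion C1–H next to the spiro centre, and O-silylation fixes the enol ether regiochemistry without epimerising C1.

Step 7
Reactants: 11 silyl enol ether
Product: 13 (5R,6S,7S,8S)-7-formyl-2,2-dimethyl-8-(propan-2-yl)-1,3-dioxaspiro[4.5]decane-6-carboxylic acid, via silyl ester aldehyde 12 (not isolated)
Conditions: O3, CH2Cl2, −78 °C; then Me2S; aqueous work-up
Reagents that add atoms: ozone, O=[O+][O-]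
Why: Ozonolysis of the silyl enol ether cleaves C7–C8 into a silyl ester and an aldehyde, so the cis ring fusion of the cyclobutane becomes the cis relationship of CO2H and CHO (the product rests as its hydroxy-lactone pseudo-acid, which protects the α-centre).

Step 8
Reactants: 13 aldehyde acid
Product: 14 (5R,6S,7S,8S)-7-ethenyl-2,2-dimethyl-8-(propan-2-yl)-1,3-dioxaspiro[4.5]decane-6-carboxylic acid
Conditions: Ph3PCH3Br, KN(SiMe3)2 (3 equiv of ylide), THF, −78 to 0 °C; work-up at pH 4
Reagents that add atoms: methyltriphenylphosphonium bromide, C[P+](c1ccccc1)(c1ccccc1)c1ccccc1.[Br-]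
Why: Wittig methylenation of the aldehyde, to which the carboxylate is inert, run cold so that olefination outruns epimerisation of the α-centre.

Step 9
Reactants: 15 2-(bromomethyl)prop-2-enoic acid
Product: 16 2-(trimethylsilyl)ethyl 2-(bromomethyl)prop-2-enoate
Conditions: 2-(trimethylsilyl)ethanol, DCC, DMAP (5 mol%), CH2Cl2, 0 °C
Reagents that add atoms: 2-(trimethylsilyl)ethanol, C[Si](C)(C)CCO
Why: Steglich esterification (carbodiimide activation, acyl transfer by DMAP) at 0 °C leaves the allylic bromide intact and installs a fluoride-labile ester.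

Step 10
Reactants: 14 vinyl acid; 16 bromomethyl acrylate
Product: 17 2-{[2-(trimethylsilyl)ethoxy]carbonyl}prop-2-en-1-yl (5R,6S,7S,8S)-7-ethenyl-2,2-dimethyl-8-(propan-2-yl)-1,3-dioxaspiro[4.5]decane-6-carboxylate
Conditions: Cs2CO3, DMF, 0 °C to rt
Reagents that add atoms: none
Why: O-Alkylation of the caesium carboxylate by the activated allylic bromide (SN2 and SN2' give the same ester) builds the ester tether without touching the α-stereocentre.

Step 11
Reactants: 17 diene ester
Product: 18 O,O-isopropylidene derivative (acetonide) of lactone diol 19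
Conditions: second-generation Hoveyda–Grubbs catalyst RuCl2(H2IMes)(=CH-C6H4-2-OiPr) (10 mol%), toluene (0.005 M), 80 °C
Reagents that add atoms: none
Why: Ring-closing metathesis starts at the monosubstituted vinyl group and closes onto the 2-substituted acrylate, helped by the cis arrangement of vinyl and ester on the cyclohexane, and the seven-membered ring fixes the alkene geometry (CH2O cis to the ring carbon, ester carbonyl trans).

Step 12
Reactants: 18 lactone acetonide
Product: 19 2-(trimethylsilyl)ethyl (5aR,6S,9R,9aS)-9-hydroxy-9-(hydroxymethyl)-1-oxo-6-(propan-2-yl)-1,3,5a,6,7,8,9,9a-octahydro-2-benzoxepine-4-carboxylate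
Conditions: AcOH/H2O (4:1), 45 °C
Reagents that add atoms: none
Why: Mild acid hydrolysis of the dioxolane spares the silylethyl ester and the lactone, and the freed axial CH2OH lies anti to the axial lactone carbonyl carbon, so it cannot translactonise.

Step 13
Reactants: 20 prop-2-yn-1-ol
Product: 21 tert-butyl(dimethyl)(prop-2-yn-1-yloxy)silane
Conditions: tBuMe2SiCl, imidazole, CH2Cl2, 0 °C to rt
Reagents that add atoms: tert-butyldimethylsilyl chloride, CC(C)(C)[Si](C)(C)Cl
Why: Standard silylation of the primary alcohol, so that the alkyne can be metallated.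

Step 14
Reactants: 21 silyl propargyl ether; 4 (S)-cryptone
Product: 24 tert-butyl{[(3S,4S)-3-{3-[(tert-butyldimethylsilyl)oxy]prop-1-yn-1-yl}-4-(propan-2-yl)cyclohex-1-en-1-yl]oxy}dimethylsilane, via lithium acetylide 22 (not isolated), via alkynylzinc bromide 23 (not isolated)
Conditions: nBuLi, THF, −78 °C; ZnBr2, 0 °C; then 4 and tBuMe2SiOSO2CF3, Et2O/THF, −40 °C
Reagents that add atoms: tert-butyldimethylsilyl trifluoromethanesulfonate, CC(C)(C)[Si](C)(C)OS(=O)(=O)C(F)(F)F
Why: Silyl-triflate-promoted conjugate addition of the alkynylzinc reagent (Kim conditions) delivers the alkynyl group to the β-carbon trans to the neighbouring isopropyl group and traps the enolate regiospecifically as its silyl enol ether.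

Step 15
Reactants: 24 silyl enol ether
Product: 25 (3S,4S)-3-{3-[(tert-butyldimethylsilyl)oxy]prop-1-yn-1-yl}-4-(propan-2-yl)cyclohex-1-en-1-yl trifluoromethanesulfonate
Conditions: CsF, PhNTf2, 1,2-dimethoxyethane, rt
Reagents that add atoms: N-phenylbis(trifluoromethanesulfonimide), O=S(=O)(N(c1ccccc1)S(=O)(=O)C(F)(F)F)C(F)(F)F
Why: Fluoride cleaves the silyl enol ether to the caesium enolate, which is O-triflated with retention of the double-bond position (alkyl silyl ethers are much slower to cleave under these conditions).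

Step 16
Reactants: 25 enol triflate
Product: 26 methyl (3S,4S)-3-{3-[(tert-butyldimethylsilyl)oxy]prop-1-yn-1-yl}-4-(propan-2-yl)cyclohex-1-ene-1-carboxylate
Conditions: Pd(OAc)2 (5 mol%), PPh3 (10 mol%), CO (1 atm), MeOH, Et3N, DMF, 40 °C
Reagents that add atoms: carbon monoxide, [C-]#[O+]; methanol, CO
Why: Palladium-catalysed methoxycarbonylation of the enol triflate (oxidative addition, CO insertion, methanolysis) puts the future CH2OH carbon on C1 of the ring.

Step 17
Reactants: 26 ring ester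
Product: 27 [(3S,4S)-3-{3-[(tert-butyldimethylsilyl)oxy]prop-1-yn-1-yl}-4-(propan-2-yl)cyclohex-1-en-1-yl]methanol
Conditions: iBu2AlH (2.5 equiv), CH2Cl2, −78 °C; aq. KNaC4H4O6 work-up
Reagents that add atoms: none
Why: 1,2-Reduction of the conjugated ester by the aluminium hydride gives the allylic alcohol and leaves the alkyne and the silyl ether untouched.

Step 18
Reactants: 27 allylic alcohol
Product: 28 tert-butyl({(3S,4S)-3-{3-[(tert-butyldimethylsilyl)oxy]prop-1-yn-1-yl}-4-(propan-2-yl)cyclohex-1-en-1-yl}methoxy)dimethylsilane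
Conditions: tBuMe2SiCl, imidazole, DMF, rt
Reagents that add atoms: tert-butyldimethylsilyl chloride, CC(C)(C)[Si](C)(C)Cl
Why: Standard silylation of the primary allylic alcohol, giving two identical fluoride-labile ethers.

Step 19
Reactants: 28 bis-silyl alkyne
Product: 29 tributyl[(1E)-3-[(tert-butyldimethylsilyl)oxy]-1-[(1S,6S)-3-{[(tert-butyldimethylsilyl)oxy]methyl}-6-(propan-2-yl)cyclohex-2-en-1-yl]prop-1-en-2-yl]stannane
Conditions: Bu3SnH (1.3 equiv), PdCl2(PPh3)2 (3 mol%), THF, 0 °C to rt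
Reagents that add atoms: tributyltin hydride, CCCC[SnH](CCCC)CCCC
Why: Palladium-catalysed syn-hydrostannation puts tin on the alkyne carbon next to the propargylic oxygen (also the less hindered carbon), and syn delivery of H and Sn leaves the CH2O group cis to the ring carbon.

Step 20
Reactants: 29 alkenylstannane
Product: 30 tert-butyl{[(2E)-2-iodo-3-[(1S,6S)-3-{[(tert-butyldimethylsilyl)oxy]methyl}-6-(propan-2-yl)cyclohex-2-en-1-yl]prop-2-en-1-yl]oxy}dimethylsilane
Conditions: I2 (1.05 equiv), CH2Cl2, 0 °C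
Reagents that add atoms: iodine, I-I
Why: Iododestannylation occurs with retention of alkene geometry and is much faster than any reaction of iodine with the trisubstituted ring alkene.

Step 21
Reactants: 30 alkenyl iodide
Product: 31 methyl (2E)-2-{[(tert-butyldimethylsilyl)oxy]methyl}-3-[(1S,6S)-3-{[(tert-butyldimethylsilyl)oxy]methyl}-6-(propan-2-yl)cyclohex-2-en-1-yl]prop-2-enoate
Conditions: PdCl2(PPh3)2 (5 mol%), CO (1 atm), MeOH, Et3N, DMF, 50 °C
Reagents that add atoms: carbon monoxide, [C-]#[O+]; methanol, CO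
Why: Palladium-catalysed methoxycarbonylation of the alkenyl iodide proceeds with retention, so the ester carbonyl ends trans to the ring carbon (E).

Step 22
Reactants: 31 methyl ester
Product: 32 (2E)-2-{[(tert-butyldimethylsilyl)oxy]methyl}-3-[(1S,6S)-3-{[(tert-butyldimethylsilyl)oxy]methyl}-6-(propan-2-yl)cyclohex-2-en-1-yl]prop-2-enoic acid
Conditions: LiOH·H2O, THF/MeOH/H2O (3:1:1), 40 °C; then aq. HCl to pH 4, 0 °C
Reagents that add atoms: lithium hydroxide, [Li+].[OH-]
Why: Saponification of the methyl ester; the silyl ethers are stable to hydroxide and the alkene geometry is unaffected.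

Step 23
Reactants: 32 acid; 19 lactone diol
Product: 34 bis(tert-butyldimethylsilyl) ether and 2-(trimethylsilyl)ethyl ester of the target, via mixed anhydride 33 (not isolated)
Conditions: 2,4,6-Cl3C6H2COCl, Et3N, THF, 0 °C to rt; then 19, DMAP, toluene, rt
Reagents that add atoms: none
Why: Yamaguchi esterification, in which the mixed anhydride acylates the primary hydroxyl of 19 selectively over the hindered tertiary one, joining the two halves without touching any stereocentre.

Step 24
Reactants: 34 protected target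
Product: 35 (5aR,6S,9R,9aS)-9-hydroxy-9-({[(2E)-2-(hydroxymethyl)-3-[(1S,6S)-3-(hydroxymethyl)-6-(propan-2-yl)cyclohex-2-en-1-yl]prop-2-enoyl]oxy}methyl)-1-oxo-6-(propan-2-yl)-1,3,5a,6,7,8,9,9a-octahydro-2-benzoxepine-4-carboxylic acid (CNP0361406.4)
Conditions: (Me2N)3S+ Me3SiF2− (TASF, 6 equiv), DMF/H2O, 0 °C to rt; pH 5 buffer work-up
Reagents that add atoms: none
Why: Fluoride-mediated global desilylation cleaves both silyl ethers and fragments the 2-(trimethylsilyl)ethyl ester (β-elimination) under near-neutral conditions that spare the lactone, the side-chain ester and the β-hydroxy ester motif.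

## Compound list

1 | 3-methylbutanal | CC(C)CC=O | starting material
2 | but-3-en-2-one | CC(=O)C=C | starting material
3 | (2S)-5-oxo-2-(propan-2-yl)hexanal | CC(C)[C@@H](C=O)CCC(C)=O | intermediate
4 | (4S)-4-(propan-2-yl)cyclohex-2-en-1-one, (S)-cryptone | CC(C)[C@@H]1CCC(=O)C=C1 | intermediate
5 | propa-1,2-diene | C=C=C | starting material
6 | (1R,5S,6S)-8-methylidene-5-(propan-2-yl)bicyclo[4.2.0]octan-2-one (cis-fused, cyclobutane trans to isopropyl) | CC(C)[C@@H]1CCC(=O)[C@H]2C(=C)C[C@@H]12 | intermediate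
7 | (1R,2R,5S,6S)-2-{[dimethyl(propan-2-yloxy)silyl]methyl}-8-methylidene-5-(propan-2-yl)bicyclo[4.2.0]octan-2-ol (formed as its magnesium alkoxide) | CC(C)[C@@H]1CC[C@](O)(C[Si](C)(C)OC(C)C)[C@H]2C(=C)C[C@@H]12 | intermediate
8 | (1R,2R,5S,6S)-2-(hydroxymethyl)-8-methylidene-5-(propan-2-yl)bicyclo[4.2.0]octan-2-ol | CC(C)[C@@H]1CC[C@](O)(CO)[C@H]2C(=C)C[C@@H]12 | intermediate
9 | acetonide of 8, (1R,2R,5S,6S)-2',2'-dimethyl-8-methylidene-5-(propan-2-yl)spiro[bicyclo[4.2.0]octane-2,4'-[1,3]dioxolane] | CC(C)[C@@H]1CC[C@]3(COC(C)(C)O3)[C@H]2C(=C)C[C@@H]12 | intermediate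
10 | cyclobutanone, (1S,2R,5S,6S)-2',2'-dimethyl-5-(propan-2-yl)spiro[bicyclo[4.2.0]octane-2,4'-[1,3]dioxolan]-8-one | CC(C)[C@@H]1CC[C@]3(COC(C)(C)O3)[C@H]2C(=O)C[C@@H]12 | intermediate
11 | trimethylsilyl enol ether of 10 (C7=C8), (1S,2R,5S,6R) | CC(C)[C@@H]1CC[C@]3(COC(C)(C)O3)[C@H]2C(O[Si](C)(C)C)=C[C@@H]12 | intermediate
12 | trimethylsilyl (5R,6S,7S,8S)-7-formyl-2,2-dimethyl-8-(propan-2-yl)-1,3-dioxaspiro[4.5]decane-6-carboxylate | CC(C)[C@@H]1CC[C@]3(COC(C)(C)O3)[C@@H](C(=O)O[Si](C)(C)C)[C@H]1C=O | intermediate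
13 | (5R,6S,7S,8S)-7-formyl-2,2-dimethyl-8-(propan-2-yl)-1,3-dioxaspiro[4.5]decane-6-carboxylic acid | CC(C)[C@@H]1CC[C@]3(COC(C)(C)O3)[C@@H](C(=O)O)[C@H]1C=O | intermediate
14 | (5R,6S,7S,8S)-7-ethenyl-2,2-dimethyl-8-(propan-2-yl)-1,3-dioxaspiro[4.5]decane-6-carboxylic acid | CC(C)[C@@H]1CC[C@]3(COC(C)(C)O3)[C@@H](C(=O)O)[C@H]1C=C | intermediate
15 | 2-(bromomethyl)prop-2-enoic acid | OC(=O)C(=C)CBr | starting material
16 | 2-(trimethylsilyl)ethyl 2-(bromomethyl)prop-2-enoate | C=C(CBr)C(=O)OCC[Si](C)(C)C | intermediate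
17 | 2-{[2-(trimethylsilyl)ethoxy]carbonyl}prop-2-en-1-yl (5R,6S,7S,8S)-7-ethenyl-2,2-dimethyl-8-(propan-2-yl)-1,3-dioxaspiro[4.5]decane-6-carboxylate | CC(C)[C@@H]1CC[C@]3(COC(C)(C)O3)[C@@H](C(=O)OCC(=C)C(=O)OCC[Si](C)(C)C)[C@H]1C=C | intermediate
18 | acetonide (C9 tertiary O and CH2O joined by CMe2) of lactone diol 19 | CC(C)[C@@H]1CC[C@]3(COC(C)(C)O3)[C@H]2C(=O)OCC(C(=O)OCC[Si](C)(C)C)=C[C@@H]12 | intermediate
19 | 2-(trimethylsilyl)ethyl (5aR,6S,9R,9aS)-9-hydroxy-9-(hydroxymethyl)-1-oxo-6-(propan-2-yl)-1,3,5a,6,7,8,9,9a-octahydro-2-benzoxepine-4-carboxylate | CC(C)[C@@H]1CC[C@](O)(CO)[C@H]2C(=O)OCC(C(=O)OCC[Si](C)(C)C)=C[C@@H]12 | intermediate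
20 | prop-2-yn-1-ol | C#CCO | starting material
21 | tert-butyl(dimethyl)(prop-2-yn-1-yloxy)silane | C#CCO[Si](C)(C)C(C)(C)C | intermediate
22 | lithium acetylide of 21 | [Li]C#CCO[Si](C)(C)C(C)(C)C | intermediate
23 | alkynylzinc bromide of 21 | Br[Zn]C#CCO[Si](C)(C)C(C)(C)C | intermediate
24 | tert-butyl{[(3S,4S)-3-{3-[(tert-butyldimethylsilyl)oxy]prop-1-yn-1-yl}-4-(propan-2-yl)cyclohex-1-en-1-yl]oxy}dimethylsilane (alkynyl trans to isopropyl) | CC(C)(C)[Si](C)(C)OCC#C[C@@H]1C=C(O[Si](C)(C)C(C)(C)C)CC[C@H]1C(C)C | intermediate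
25 | (3S,4S)-3-{3-[(tert-butyldimethylsilyl)oxy]prop-1-yn-1-yl}-4-(propan-2-yl)cyclohex-1-en-1-yl trifluoromethanesulfonate | CC(C)(C)[Si](C)(C)OCC#C[C@@H]1C=C(OS(=O)(=O)C(F)(F)F)CC[C@H]1C(C)C | intermediate
26 | methyl (3S,4S)-3-{3-[(tert-butyldimethylsilyl)oxy]prop-1-yn-1-yl}-4-(propan-2-yl)cyclohex-1-ene-1-carboxylate | CC(C)(C)[Si](C)(C)OCC#C[C@@H]1C=C(C(=O)OC)CC[C@H]1C(C)C | intermediate
27 | [(3S,4S)-3-{3-[(tert-butyldimethylsilyl)oxy]prop-1-yn-1-yl}-4-(propan-2-yl)cyclohex-1-en-1-yl]methanol | CC(C)(C)[Si](C)(C)OCC#C[C@@H]1C=C(CO)CC[C@H]1C(C)C | intermediate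
28 | tert-butyl({(3S,4S)-3-{3-[(tert-butyldimethylsilyl)oxy]prop-1-yn-1-yl}-4-(propan-2-yl)cyclohex-1-en-1-yl}methoxy)dimethylsilane | CC(C)(C)[Si](C)(C)OCC#C[C@@H]1C=C(CO[Si](C)(C)C(C)(C)C)CC[C@H]1C(C)C | intermediate
29 | tributyl[(1E)-3-[(tert-butyldimethylsilyl)oxy]-1-[(1S,6S)-3-{[(tert-butyldimethylsilyl)oxy]methyl}-6-(propan-2-yl)cyclohex-2-en-1-yl]prop-1-en-2-yl]stannane | CCCC[Sn](CCCC)(CCCC)/C(=C/[C@@H]1C=C(CO[Si](C)(C)C(C)(C)C)CC[C@H]1C(C)C)CO[Si](C)(C)C(C)(C)C | intermediate
30 | tert-butyl{[(2E)-2-iodo-3-[(1S,6S)-3-{[(tert-butyldimethylsilyl)oxy]methyl}-6-(propan-2-yl)cyclohex-2-en-1-yl]prop-2-en-1-yl]oxy}dimethylsilane | I/C(=C/[C@@H]1C=C(CO[Si](C)(C)C(C)(C)C)CC[C@H]1C(C)C)CO[Si](C)(C)C(C)(C)C | intermediate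
31 | methyl (2E)-2-{[(tert-butyldimethylsilyl)oxy]methyl}-3-[(1S,6S)-3-{[(tert-butyldimethylsilyl)oxy]methyl}-6-(propan-2-yl)cyclohex-2-en-1-yl]prop-2-enoate | COC(=O)/C(=C/[C@@H]1C=C(CO[Si](C)(C)C(C)(C)C)CC[C@H]1C(C)C)CO[Si](C)(C)C(C)(C)C | intermediate
32 | (2E)-2-{[(tert-butyldimethylsilyl)oxy]methyl}-3-[(1S,6S)-3-{[(tert-butyldimethylsilyl)oxy]methyl}-6-(propan-2-yl)cyclohex-2-en-1-yl]prop-2-enoic acid | OC(=O)/C(=C/[C@@H]1C=C(CO[Si](C)(C)C(C)(C)C)CC[C@H]1C(C)C)CO[Si](C)(C)C(C)(C)C | intermediate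
33 | mixed anhydride of 32 with 2,4,6-trichlorobenzoic acid | O=C(OC(=O)c1c(Cl)cc(Cl)cc1Cl)/C(=C/[C@@H]1C=C(CO[Si](C)(C)C(C)(C)C)CC[C@H]1C(C)C)CO[Si](C)(C)C(C)(C)C | intermediate
34 | target with both side-chain hydroxyls as tert-butyldimethylsilyl ethers and the ring acid as 2-(trimethylsilyl)ethyl ester | CC(C)[C@@H]1CC[C@](O)(COC(=O)/C(=C/[C@@H]2C=C(CO[Si](C)(C)C(C)(C)C)CC[C@H]2C(C)C)CO[Si](C)(C)C(C)(C)C)[C@H]2C(=O)OCC(C(=O)OCC[Si](C)(C)C)=C[C@@H]12 | intermediate
35 | (5aR,6S,9R,9aS)-9-hydroxy-9-({[(2E)-2-(hydroxymethyl)-3-[(1S,6S)-3-(hydroxymethyl)-6-(propan-2-yl)cyclohex-2-en-1-yl]prop-2-enoyl]oxy}methyl)-1-oxo-6-(propan-2-yl)-1,3,5a,6,7,8,9,9a-octahydro-2-benzoxepine-4-carboxylic acid | CC(C)[C@@H]1CC[C@](O)(COC(=O)/C(=C/[C@@H]2C=C(CO)CC[C@H]2C(C)C)CO)[C@H]2C(=O)OCC(C(=O)O)=C[C@@H]12 | target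

## Step count and fallbacks

Total step count: 24.
Longest linear sequence: 13 steps (steps 1, 2, 3, 4, 5, 6, 7, 8, 10, 11, 12, 23, 24). The acid branch is 12 steps (1, 14 to 22, 23, 24).

Steps most likely to fail:

Step 11 (ring-closing metathesis onto an electron-poor 1,1-disubstituted acrylate). The fallback sets out from vinyl acid 14 and comes back at lactone 18. The caesium salt of 14 is O-alkylated with 3-chloro-2-(chloromethyl)prop-1-ene (Cs2CO3, DMF) to give the 2-(chloromethyl)allyl ester F1. Its electron-neutral 1,1-disubstituted olefin closes far more readily with the second-generation Grubbs catalyst RuCl2(H2IMes)(PCy3)(=CHPh) in CH2Cl2 at 40 °C, giving the chloromethyl lactone F2. The allylic chloride is oxidised with N-methylmorpholine N-oxide in MeCN (Ganem oxidation) to the enal F3, and Pinnick oxidation (NaClO2, NaH2PO4, 2-methylbut-2-ene) gives the ring acid F4. Esterification of F4 with 2-(trimethylsilyl)ethanol (EDC·HCl, DMAP) returns to 18. The carboxyl carbon is thus raised to the acid level only after the ring is closed.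

Step 19 (regiochemistry of the hydrostannation). The fallback sets out from alkyne 28 and comes back at iodide 30. Hydrozirconation with Cp2Zr(H)Cl in THF at rt, using a slight excess so that zirconium equilibrates to the less hindered alkyne carbon next to CH2OSi, gives by syn addition the alkenylzirconocene chloride F5, which is not isolated. Iodinolysis with I2 at 0 °C then gives 30 with retention, with no tin intermediate.

Step 23 (acylation of a neopentyl-type primary alcohol by a hindered, isomerisation-prone acrylic acid). The fallback sets out from diol 19 and comes back at 34. Mitsunobu cyclodehydration of the 1,2-diol (PPh3, diisopropyl azodicarboxylate, THF) activates the primary hydroxyl and closes the spiro-epoxide F6 with retention at the tertiary carbon. Heating F6 with acid 32 and Cs2CO3 (0.5 equiv) in DMF at 70 °C opens the epoxide at its CH2 terminus by the carboxylate. This gives the tertiary alcohol and primary ester of 34 without any activation of the acyl group.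

Further compounds
F1 | step 11 | 2-(chloromethyl)prop-2-en-1-yl (5R,6S,7S,8S)-7-ethenyl-2,2-dimethyl-8-(propan-2-yl)-1,3-dioxaspiro[4.5]decane-6-carboxylate | CC(C)[C@@H]1CC[C@]3(COC(C)(C)O3)[C@@H](C(=O)OCC(=C)CCl)[C@H]1C=C
F2 | step 11 | analogue of lactone 18 carrying CH2Cl in place of the silylethyl ester group | CC(C)[C@@H]1CC[C@]3(COC(C)(C)O3)[C@H]2C(=O)OCC(CCl)=C[C@@H]12
F3 | step 11 | analogue of lactone 18 carrying CHO in place of the silylethyl ester group | CC(C)[C@@H]1CC[C@]3(COC(C)(C)O3)[C@H]2C(=O)OCC(C=O)=C[C@@H]12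
F4 | step 11 | free carboxylic acid corresponding to ester 18 | CC(C)[C@@H]1CC[C@]3(COC(C)(C)O3)[C@H]2C(=O)OCC(C(=O)O)=C[C@@H]12
F5 | step 19 | chlorobis(cyclopentadienyl)[(1E)-3-(silyloxy)-1-(cyclohexenyl)prop-1-en-2-yl]zirconium derived from 28 | Cl[Zr](C1C=CC=C1)(C1C=CC=C1)/C(=C/[C@@H]1C=C(CO[Si](C)(C)C(C)(C)C)CC[C@H]1C(C)C)CO[Si](C)(C)C(C)(C)C
F6 | step 23 | spiro-epoxide of 19 (C9–O and C9–CH2 closed to an oxirane, configuration at C9 retained) | CC(C)[C@@H]1CC[C@]3(CO3)[C@H]2C(=O)OCC(C(=O)OCC[Si](C)(C)C)=C[C@@H]12
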